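**Retrosynthetic overview**
- Target ⇐ global O‑debenzylation of a hepta‑O‑benzyl ester ⇐ acylation of a (2R,3R)‑cis‑flavan‑3‑ol with tri‑O‑benzylgalloyl chloride.
- cis‑Flavan‑3‑ol ⇐ L‑Selectride reduction of a (2R)‑flavan‑3‑one ⇐ Baeyer–Villiger excision of the formyl carbon of a (2R)‑2‑aryl‑2H‑chromene‑3‑carbaldehyde.
- The pyran ring is the only ring built (all three benzene rings are purchased). It is closed by an intramolecular aldol condensation in an organocatalytic oxa‑Michael/aldol cascade between an A‑ring salicylaldehyde and a B‑ring cinnamaldehyde; the oxa‑Michael sets C2.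
- Three fragments: salicylaldehyde from phloroglucinol (3 steps), cinnamaldehyde from methyl gallate (5 steps), galloyl chloride from methyl gallate (3 steps).

Assumption: the target is the (2R,3R), 2,3‑cis (epi) isomer, as encoded by the SMILES.
Assumption: numbered compounds are starting materials, isolated intermediates and the target; reagents are given by name and SMILES inside each step.

---

**A‑ring fragment**

Step 1
Reactants: 1 phloroglucinol
Product: 2 1,3,5‑tris(benzyloxy)benzene
Conditions: BnBr (3.3 equiv), K2CO3, DMF, rt → 50 °C; recrystallise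
Reagents that add atoms: benzyl bromide, BrCc1ccccc1
Why: Williamson etherification; carbonate in DMF favours O‑ over C‑alkylation and the symmetrical triether crystallises away from C‑benzylated by‑products.

Step 2
Reactants: 2 1,3,5‑tris(benzyloxy)benzene
Product: 3 2,4,6‑tris(benzyloxy)benzaldehyde
Conditions: POCl3, DMF, 0 °C → rt; aq. NaOAc
Reagents that add atoms: DMF, CN(C)C=O (formyl carbon); water, O (carbonyl oxygen on hydrolysis)
Why: Vilsmeier–Haack formylation of a very electron‑rich arene; all three ring positions are equivalent and the product is deactivated, so it stops at mono‑formylation.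

Step 3
Reactants: 3 2,4,6‑tris(benzyloxy)benzaldehyde
Product: 4 4,6‑bis(benzyloxy)‑2‑hydroxybenzaldehyde
Conditions: MgBr2·OEt2 (1.3 equiv), toluene/Et2O, reflux
Reagents that add atoms: none
Why: chelation‑directed Lewis‑acid debenzylation removes only a benzyl ortho to the carbonyl; the resulting magnesium phenoxide chelate shuts down the second cleavage.

**B‑ring fragment**

Step 4
Reactants: 5 methyl gallate
Product: 6 methyl 3,5‑dihydroxy‑4‑methoxybenzoate
Conditions: MeI (1.1 equiv), Li2CO3, DMF, 40 °C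
Reagents that add atoms: iodomethane, CI
Why: regioselective Williamson methylation; the 4‑OH, para to the ester, is the most acidic and is the only one appreciably ionised by the weak base.

Step 5
Reactants: 6 methyl 3,5‑dihydroxy‑4‑methoxybenzoate
Product: 7 methyl 3,5‑bis(benzyloxy)‑4‑methoxybenzoate
Conditions: BnBr (2.3 equiv), K2CO3, DMF, 60 °C
Reagents that add atoms: benzyl bromide, BrCc1ccccc1
Why: exhaustive Williamson benzylation of the two remaining phenols.

Step 6
Reactants: 7 methyl 3,5‑bis(benzyloxy)‑4‑methoxybenzoate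
Product: 8 [3,5‑bis(benzyloxy)‑4‑methoxyphenyl]methanol
Conditions: LiAlH4, THF, 0 °C
Reagents that add atoms: none
Why: hydride reduction of the ester to the benzylic alcohol; aryl ethers are inert.

Step 7
Reactants: 8 [3,5‑bis(benzyloxy)‑4‑methoxyphenyl]methanol
Product: 9 3,5‑bis(benzyloxy)‑4‑methoxybenzaldehyde
Conditions: activated MnO2, CH2Cl2, rt
Reagents that add atoms: none
Why: selective benzylic alcohol oxidation that stops at the aldehyde.

Step 8
Reactants: 9 3,5‑bis(benzyloxy)‑4‑methoxybenzaldehyde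
Product: 10 (E)‑3‑[3,5‑bis(benzyloxy)‑4‑methoxyphenyl]prop‑2‑enal
Conditions: Ph3P=CHCHO (1.15 equiv), toluene, 80 °C
Reagents that add atoms: (triphenylphosphoranylidene)acetaldehyde, O=CC=P(c1ccccc1)(c1ccccc1)c1ccccc1
Why: Wittig two‑carbon homologation with a stabilised ylide gives the E‑enal; limiting the ylide suppresses dienal formation.

**Fragment union and ring closure**

Step 9 (key step)
Reactants: 4 4,6‑bis(benzyloxy)‑2‑hydroxybenzaldehyde; 10 (E)‑3‑[3,5‑bis(benzyloxy)‑4‑methoxyphenyl]prop‑2‑enal (1.5 equiv)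
Product: 11 (2R)‑5,7‑bis(benzyloxy)‑2‑[3,5‑bis(benzyloxy)‑4‑methoxyphenyl]‑2H‑chromene‑3‑carbaldehyde
Conditions: (S)‑α,α‑diphenylprolinol TMS ether (20 mol %), 2‑nitrobenzoic acid (20 mol %), 4 Å MS, toluene, rt
Reagents that add atoms: none (water is lost)
Why: iminium/enamine domino oxa‑Michael/intramolecular aldol condensation. The phenol adds to the β‑carbon of the E‑iminium on the face away from the CPh2OTMS group, which by the standard shielding model gives 2R (sense to be confirmed on the first batch). The resulting enamine then closes the pyran ring onto the ortho aldehyde and dehydrates.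

Step 10
Reactants: 11 the (2R)‑chromene‑3‑carbaldehyde
Product: 12 (2R)‑5,7‑bis(benzyloxy)‑2‑[3,5‑bis(benzyloxy)‑4‑methoxyphenyl]‑2H‑chromen‑3‑yl formate
Conditions: mCPBA (1.05 equiv), Na2HPO4, CH2Cl2, 0 °C
Reagents that add atoms: mCPBA, OOC(=O)c1cccc(Cl)c1 (one oxygen)
Why: Baeyer–Villiger oxidation of the enal; the alkenyl group, part of a vinylogous trialkoxyaryl π‑system, migrates in preference to hydride, giving the enol formate. C2 is not involved, and limiting the peracid avoids epoxidising the product.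

Step 11
Reactants: 12 the (2R)‑enol formate
Product: 13 (2R)‑5,7‑bis(benzyloxy)‑2‑[3,5‑bis(benzyloxy)‑4‑methoxyphenyl]chroman‑3‑one
Conditions: KHCO3 (0.5 equiv), degassed MeOH/THF, 0 °C, 30 min; use crude at once
Reagents that add atoms: none
Why: mild transesterification of the labile formate releases the C3–C4 enol, which ketonises by protonation at C4; the short, cold, weakly basic treatment leaves the C2–H untouched.

Step 12
Reactants: 13 the (2R)‑flavan‑3‑one
Product: 14 (2R,3R)‑5,7‑bis(benzyloxy)‑2‑[3,5‑bis(benzyloxy)‑4‑methoxyphenyl]chroman‑3‑ol (2,3‑cis)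
Conditions: L‑Selectride, LiBr, THF, −78 °C; then aq. NaOH/H2O2; recrystallise
Reagents that add atoms: none
Why: substrate‑controlled ketone reduction; the bulky hydride attacks C3 from the face opposite the C2 aryl, so the new OH is cis to the aryl (3R). Recrystallisation can raise the ee.

**Galloyl fragment**

Step 13
Reactants: 5 methyl gallate
Product: 15 methyl 3,4,5‑tris(benzyloxy)benzoate
Conditions: BnBr (3.5 equiv), K2CO3, DMF, 60 °C
Reagents that add atoms: benzyl bromide, BrCc1ccccc1
Why: exhaustive Williamson benzylation.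

Step 14
Reactants: 15 methyl 3,4,5‑tris(benzyloxy)benzoate
Product: 16 3,4,5‑tris(benzyloxy)benzoic acid
Conditions: NaOH, MeOH/THF/H2O, reflux; then HCl
Reagents that add atoms: hydroxide/water, O (acid OH oxygen)
Why: saponification; benzyl ethers are stable to base.

Step 15
Reactants: 16 3,4,5‑tris(benzyloxy)benzoic acid
Product: 17 3,4,5‑tris(benzyloxy)benzoyl chloride
Conditions: (COCl)2, cat. DMF, CH2Cl2, 0 °C → rt
Reagents that add atoms: oxalyl chloride, ClC(=O)C(=O)Cl (chlorine)
Why: Vilsmeier‑type acid chloride formation under neutral conditions.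

**Endgame**

Step 16
Reactants: 14 the (2R,3R)‑cis‑flavan‑3‑ol; 17 3,4,5‑tris(benzyloxy)benzoyl chloride (1.5 equiv)
Product: 18 (2R,3R)‑5,7‑bis(benzyloxy)‑2‑[3,5‑bis(benzyloxy)‑4‑methoxyphenyl]chroman‑3‑yl 3,4,5‑tris(benzyloxy)benzoate
Conditions: DMAP, Et3N, CH2Cl2, 0 °C → rt
Reagents that add atoms: none beyond reactant 17
Why: DMAP‑catalysed acylation of the secondary alcohol at oxygen, so both stereocentres are retained.

Step 17
Reactants: 18 the hepta‑O‑benzyl ester
Product: 19 4'‑O‑methylepigallocatechin‑3‑O‑gallate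
Conditions: H2 (1 atm), 20 % Pd(OH)2/C, THF/MeOH, rt; filter under inert gas
Reagents that add atoms: none
Why: hydrogenolysis removes all seven benzyl ethers; the methyl ether, the ester and both stereocentres are unaffected under these neutral conditions.

---

**Compound list**

1 | phloroglucinol | Oc1cc(O)cc(O)c1 | starting material
2 | 1,3,5‑tris(benzyloxy)benzene | c1ccc(COc2cc(OCc3ccccc3)cc(OCc3ccccc3)c2)cc1 | intermediate
3 | 2,4,6‑tris(benzyloxy)benzaldehyde | O=Cc1c(OCc2ccccc2)cc(OCc2ccccc2)cc1OCc1ccccc1 | intermediate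
4 | 4,6‑bis(benzyloxy)‑2‑hydroxybenzaldehyde | O=Cc1c(O)cc(OCc2ccccc2)cc1OCc1ccccc1 | intermediate
5 | methyl gallate | COC(=O)c1cc(O)c(O)c(O)c1 | starting material
6 | methyl 3,5‑dihydroxy‑4‑methoxybenzoate | COC(=O)c1cc(O)c(OC)c(O)c1 | intermediate
7 | methyl 3,5‑bis(benzyloxy)‑4‑methoxybenzoate | COC(=O)c1cc(OCc2ccccc2)c(OC)c(OCc2ccccc2)c1 | intermediate
8 | [3,5‑bis(benzyloxy)‑4‑methoxyphenyl]methanol | OCc1cc(OCc2ccccc2)c(OC)c(OCc2ccccc2)c1 | intermediate
9 | 3,5‑bis(benzyloxy)‑4‑methoxybenzaldehyde | O=Cc1cc(OCc2ccccc2)c(OC)c(OCc2ccccc2)c1 | intermediate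
10 | (E)‑3‑[3,5‑bis(benzyloxy)‑4‑methoxyphenyl]prop‑2‑enal | O=C/C=C/c1cc(OCc2ccccc2)c(OC)c(OCc2ccccc2)c1 | intermediate
11 | (2R)‑5,7‑bis(benzyloxy)‑2‑[3,5‑bis(benzyloxy)‑4‑methoxyphenyl]‑2H‑chromene‑3‑carbaldehyde | O=CC1=Cc2c(OCc3ccccc3)cc(OCc3ccccc3)cc2O[C@@H]1c1cc(OCc2ccccc2)c(OC)c(OCc2ccccc2)c1 | intermediate
12 | (2R)‑5,7‑bis(benzyloxy)‑2‑[3,5‑bis(benzyloxy)‑4‑methoxyphenyl]‑2H‑chromen‑3‑yl formate | O=COC1=Cc2c(OCc3ccccc3)cc(OCc3ccccc3)cc2O[C@@H]1c1cc(OCc2ccccc2)c(OC)c(OCc2ccccc2)c1 | intermediate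
13 | (2R)‑5,7‑bis(benzyloxy)‑2‑[3,5‑bis(benzyloxy)‑4‑methoxyphenyl]chroman‑3‑one | O=C1Cc2c(OCc3ccccc3)cc(OCc3ccccc3)cc2O[C@@H]1c1cc(OCc2ccccc2)c(OC)c(OCc2ccccc2)c1 | intermediate
14 | (2R,3R)‑5,7‑bis(benzyloxy)‑2‑[3,5‑bis(benzyloxy)‑4‑methoxyphenyl]chroman‑3‑ol | O[C@@H]1Cc2c(OCc3ccccc3)cc(OCc3ccccc3)cc2O[C@@H]1c1cc(OCc2ccccc2)c(OC)c(OCc2ccccc2)c1 | intermediate
15 | methyl 3,4,5‑tris(benzyloxy)benzoate | COC(=O)c1cc(OCc2ccccc2)c(OCc2ccccc2)c(OCc2ccccc2)c1 | intermediate
16 | 3,4,5‑tris(benzyloxy)benzoic acid | OC(=O)c1cc(OCc2ccccc2)c(OCc2ccccc2)c(OCc2ccccc2)c1 | intermediate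
17 | 3,4,5‑tris(benzyloxy)benzoyl chloride | O=C(Cl)c1cc(OCc2ccccc2)c(OCc2ccccc2)c(OCc2ccccc2)c1 | intermediate
18 | (2R,3R)‑5,7‑bis(benzyloxy)‑2‑[3,5‑bis(benzyloxy)‑4‑methoxyphenyl]chroman‑3‑yl 3,4,5‑tris(benzyloxy)benzoate | O=C(O[C@@H]1Cc2c(OCc3ccccc3)cc(OCc3ccccc3)cc2O[C@@H]1c1cc(OCc2ccccc2)c(OC)c(OCc2ccccc2)c1)c1cc(OCc2ccccc2)c(OCc2ccccc2)c(OCc2ccccc2)c1 | intermediate
19 | 4'‑O‑methylepigallocatechin‑3‑O‑gallate | COc1c(O)cc([C@H]2Oc3cc(O)cc(O)c3C[C@H]2OC(=O)c2cc(O)c(O)c(O)c2)cc1O | target

---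

**Totals**
- Total steps: 17.
- Longest linear sequence: 11 steps (5 → 6 → 7 → 8 → 9 → 10 → 11 → 12 → 13 → 14 → 18 → 19), i.e. 11/17 ≈ 0.65. The A‑ring branch is 9 steps to the target and the galloyl branch 5.

**Three steps most likely to fail, with fallbacks**
1. Step 9. The 6‑benzyloxy, electron‑rich salicylaldehyde may close slowly, letting the reversible oxa‑Michael erode ee. Fallback: switch to the chalcone route. Condense 2‑hydroxy‑4,6‑bis(benzyloxy)acetophenone with aldehyde 9, close the ring by intramolecular oxa‑Michael to the racemic flavanone, and resolve by asymmetric transfer hydrogenation (Ru–TsDPEN). Then dehydrate to the flav‑3‑ene, hydroborate, oxidise to ketone 13 and rejoin at Step 12.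
2. Step 10. The Baeyer–Villiger may over‑oxidise the electron‑rich enol formate or give the carboxylic acid by hydride migration. Fallback: excise the carbon through nitrogen instead. Pinnick‑oxidise 11 to the chromene‑3‑carboxylic acid, run a Curtius rearrangement (DPPA, Et3N) to the vinyl isocyanate, and hydrolyse mildly to the same ketone 13.
3. Step 11 (with Step 12). Ketone 13 may partly epimerise at C2 or autoxidise, lowering ee. Fallback: stop relying on C2 for control. Deliberately equilibrate C2 and reduce under Noyori–Ikariya transfer hydrogenation with dynamic kinetic resolution, so the catalyst sets both centres of cis‑14; failing that, resolve 14 by lipase acylation.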